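A leftover comes first: if the protic impurity takes partner one for one and the substrate takes its own charge of partner, flask zeta is left with 0.0375 M of partner, so substrate is the limiting reagent and partner doesn't stop zeta.

| flask | substrate | partner | protic impurity | temperature | remark | time |
|---|---|---|---|---|---|---|
| Saturday's | 0.025 M | 0.090 M | 2.5 mM | 15 °C | run made earlier |  |
| Friday's | 0.038 M | 0.090 M | 2.5 mM | 50 °C | run made earlier |  |
| zeta | 0.050 M | 0.0900 M | 2.50 mM | 50 °C |  | 40 min |
| alpha | 0.050 M | 0.0900 M | 2.50 mM | 80 °C |  | 40 min |
| theta | 0.050 M | 0.0900 M | 2.50 mM | 20 °C |  | 40 min |

| run | time / min | product / % | substrate / % |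
|---|---|---|---|
| Saturday's | 15.0 | 1 | 100 |
| Saturday's | 30.0 | 1 | 100 |
| Saturday's | 50.0 | 3 | 101 |
| Saturday's | 80.0 | 1 | 99 |
| Saturday's | 150 | 2 | 95 |
| Saturday's | 240 | 41 | 59 |
| Friday's | 3.00 | 1 | 99 |
| Friday's | 5.00 | 2 | 98 |
| Friday's | 8.00 | 2 | 94 |
| Friday's | 15.0 | 14 | 86 |
| Friday's | 25.0 | 56 | 47 |
| Friday's | 40.0 | 93 | 9 |

(scatter of a reading: 1.5 percentage points)

- which flask leads in amount of product, in percent of the substrate charged ("all alike" within 1.5 percentage points) (zeta / alpha / theta / all alike)
- how much product is there at the end, in percent of the substrate charged: zeta
- how much product is there at the end, in percent of the substrate charged: alpha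
- how much product is there at the end, in percent of the substrate charged: theta

- the earlier runs were read with a standard deviation of 1.5 percentage points

Both runs lie flat and then climb, as a reaction feeding on its own product does (autocatalysis). If the rate goes with substrate, partner and product together and partner changes little, ln(product/substrate) climbs in a straight line. In Friday's run it climbs at 0.199 /min. Dividing by the substrate charge and by the free partner at mid-stretch, 0.0742 M, gives the growth constant, 1.18 /M²/s, a reading from two points. An objection is that the impurity may matter, but taken as quenched at once it removes 2.78% of the partner, and that share is already subtracted in the free partner above.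

Friday's line, run back to time zero, starts 4.80 below even. Suppose this start is the same percentage for any substrate charge. Zeta, with partner 0.0625 M at half conversion, grows at 0.221 /min, gaining 8.82 in its time, which gives 98.2%.

Theta has twice the charge of Saturday's run and is a little warmer. Saturday's constant, read the same way, is 0.315 /M²/s, though its lower point lies close to the scatter. Saturday's run still reads 2% at 150 min, and theta is read at 40 min. The objection is theta's larger charge and its warmth, but Saturday's flat stretch lasts 3.75 times theta's time against a charge ratio of 2.00, so by my reckoning theta stays near Saturday's flat readings. The constant reads larger in Friday's run than in Saturday's, so alpha should lead, unless product is lost at a heat no run has tried.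

The forecast names alpha, with 92% for zeta (range 80% to 98%), 98% for alpha (90% to 100%) and 1% for theta (0% to 4%), starting from the view that “almost no product forms at first”.

The flasks give 96.8% for zeta, >99.9% for alpha and 0.951% for theta, so alpha leads.

    substrate + partner + product → 2 product (k = 1.20 /M²/s, Ea = 37.0 kJ/mol)
    substrate + partner → product (k = 2.00 × 10⁻⁴ /M/s, Ea = 89.0 kJ/mol)
    partner + protic impurity → quenched reagent (k = 0.210 /M/s, Ea = 45.0 kJ/mol)
    (constants at 50 °C)

The growth constant overshot zeta by 1.4 points. Theta's small figure belongs to the hour of reading: theta holds 0.951% of product at 40 min against >99.9% at 400 min. A neighbour of zeta, charged with 0.020 M of substrate, grows at 0.109 /min, half of zeta's rate, and so gains 4.38 against the start of 4.80, which gives 39.7%. The computed neighbour holds 52.7% of product, with 47.3% of substrate remaining.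

The numbers in the tables are simulated from invented constants; scatter was added.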